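## The problem

Ring A atoms carry carvone numbers throughout (C1 spiro carbon, C2 the C(CH3)OH carbon, C3 and C4 CH2, C5 the alkylidene carbon, C6 the CH bearing the arm), and ring B atoms are C1' (carbinol), C2' (CH bearing the trienyl chain), C3' and C4' (CH2, C4' on the spiro carbon). The target is a spiro[4.5]decane: cyclohexane ring A and cyclopentane ring B share the quaternary carbon C1, which is flanked by the tertiary carbinol C2, the arm-bearing C6 and the secondary carbinol C1'. Five stereocentres must be set (C1, C2, C6, C1', C2'). C6 can govern the face of an oxygen delivered to C1/C2, a C2 oxygen can fix C1 through a stereospecific shift, and the free C2 hydroxyl can then steer hydride to C1'. C2' is the weak point, because it lies 1,3 to the spiro carbon across a planar carbon and feels the ring A substituents only from a distance. Two alkene geometries also count: the tetrasubstituted enal (formyl syn to C6) and the trisubstituted C(CH2OH)=CH bond of the chain. The β-hydroxy ketone stage is open to retro-aldol cleavage, the enal to deconjugation, and the triene with its prenyl terminus and allylic alcohol to acid and to allylic oxidants, so the chain and the free aldehyde have to come last. The feature that opens the route is the 1,3-dioxygenated unit O–C2–C1–C1': this is the retron of a semipinacol shift of a 2,3-epoxy alcohol. In addition, ring A with its C2 methyl and three-carbon branch on C5 is a p-menthane skeleton.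

## Retrosynthesis

Target 40 is traced to its dimethyl acetal 39, and 39 to the α-alkylidene γ-lactone 38. No skeletal bond is cut. The 1,4-diol made up of the C1' hydroxyl and the side-chain CH2OH is read as a reduced cis-fused lactone, and the arm hydroxyl as a pivalate. This stores two hydroxyls and the cis relation of C1'–O and C2'–C in one rigid ring. The forward step needs only a 1,2-selective hydride (i-Bu2AlH) that leaves the acetal alone, and then mild acid.

Lactone 38 is cut at the trisubstituted C=C into lactone 30 and dienal 34 (aldol condensation). The neighbouring cut, direct alkenylation α to the ring B ketone, would pass through a β,γ-unsaturated ketone with a doubly activated α-hydrogen. The aldol cut brings the whole trienyl chain in one piece after all oxidations of the core are done. The forward reaction must give the E alkylidene lactone.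

Dienal 34 is cut between its enal carbon and the 2-substituted diene carbon (Heck reaction) to enol triflate 33 and acrolein, and 33 comes from 6-methylhept-5-en-2-one 31 by kinetic enolisation. This two-step branch is simpler than olefination routes and fixes the E enal by the mechanism of the coupling.

Acetal 30 goes back through enal 29 and its exo-methylene isomer 28 to the isopropenyl lactone 26. No bond is cut; the isopropenyl methyl is oxidised and the double bond moved into the tetrasubstituted position. This must precede the arrival of the prenyl terminus, which SeO2 would attack, and it can follow the arm chemistry because the lactone, pivalate and tertiary alcohol are inert to it. The forward isomerisation relies on thermodynamic control of position and geometry.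

Pivalate 26 comes from alcohol 25 and this from allyl lactone 23 by anti-Markovnikov hydration. The allyl group is traced back through ketone 18 and the primary triflate 17 to alcohol 16, cutting the CH2–CH bond (vinyl cuprate displacement). This two-carbon extension is preferred to an oxidation–olefination sequence, which would leave an ester or an extra alkene to be reduced beside a ketone or lactone. Alcohol 16 comes from the bis-silyl ether 15 and this from hydroxy ketone 14.

Lactone 23 is opened to hydroxy ester 22, which is the product of hydroxyl-directed reduction of β-hydroxy ketone 21. Compound 21 arises from silyl ether 20, and the C2'–CH2 bond of 20 is cut to the enolate of 18 and ethyl bromoacetate. The ketone has only one enolisable side, so regiochemistry is not an issue. The forward alkylation has to pick the face of ring B syn to C6, and the reduction has to deliver hydride from the C2 side.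

The key cut takes 14 back to epoxy cyclobutanol 13: the C1–C4' bond is broken and re-formed as a cyclobutane bond, and the C2 hydroxyl becomes the epoxide oxygen. Against an aldol or alkylation approach to the quaternary carbon, this forms ring B, the spiro centre and the cis C2–OH/C1' relation in one stereospecific event from a precursor with one ring fewer.

Precursor 13 comes from epoxy diol 12 and this from diol 11 by hydroxyl-directed epoxidation. The C1–cyclobutane bond of 11 is cut to alkenylstannane 7 and cyclobutanone 8. Stannane 7 comes from enol triflate 6, and 6 from silyl ether 4, hydroxymethyl ketone 3 and (S)-carvone 1. The single stereocentre of carvone sets C6 by trans alkylation and is itself erased in step 18.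

## Roads not taken

Alternative 1: The cut is made on ring A at the bond from the arm-bearing CH to its arm and at the bond from the quaternary carbon to an allyl group. In the forward step Cu(OTf)2 with a chiral phosphoramidite would add a 3-(silyloxy)propylzinc reagent to the β-carbon of the ketal-protected enone ester A1, and the zinc enolate would be allylated to give A2. Merits: two C–C bonds and two adjacent stereocentres in one flask, absolute configuration from the catalyst, and the arm arriving at full length. In that respect it is clearly shorter than the chosen plan, which spends steps 10, 11, 15 and 16 on the arm. Weak points: the β-carbon of A1 sits next to the ketal carbon and is hindered, and enantiocontrol with a functionalised zinc reagent on a 2-carboalkoxy enone is less secure than on simple enones. After A2 the tertiary carbinol must come from methyl addition to a ketone beside the quaternary carbon with no handle for facial control. Ring B still has to be closed from allyl and ester, and the ketal carbon must become the tetrasubstituted enal by olefination of a hindered ketone without geometric control. The chosen plan sets against the shorter arm the fact that one stereospecific shift gives ring B, the quaternary centre and the C2 carbinol together.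

Alternative 2: The cut is the bond between the ring A alkene carbon C5 and C4. Forward, the vinyl group of triflate A3 would be hydroborated with 9-BBN and the alkylborane coupled with the enol triflate under PdCl2(dppf) to close ring A and give A4. Merit: the geometry of the tetrasubstituted alkene is fixed by the enol triflate and carried through a stereoretentive coupling. This is better than the chosen plan, which relies on a thermodynamic isomerisation (step 18). Weak points: A3 needs the quaternary centre with both neighbours (C2 and C6) built on an open chain, with no ring to relay configuration, and a geometrically pure enol triflate of a branched α-methyl β-keto ester. A six-membered closure onto a fully substituted alkenyl triflate also invites protodeboronation and β-hydride loss, and ring B in A4 is only a cyclopentene still lacking C1'–O and the C2' chain. The chosen plan answers with a cheap relay of three contiguous centres from carvone. It also argues that allylic 1,3-strain places the formyl group, not the methyl, next to C6 at equilibrium.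

Alternative 3: The cut is the C1'–C2' bond. Forward, Me2AlCl would promote an intramolecular carbonyl-ene reaction of aldehyde A5 with its homoprenyl alkene to give the cis-2-isopropenylcyclopentanol A6. Merits: ring B closes with both of its stereocentres and the cis relation of hydroxyl and alkenyl group in one step, along a plausible biogenetic line. Here it is better than the chosen plan, which needs steps 12–14 for the same result and rests C2' on remote shielding. Weak points: nothing secures the facial course of the ene reaction relative to the C2 and C6 sides of the spiro centre. The isopropenyl group of A6 has its double bond in the wrong place, so the trisubstituted C(CH2OH)=CH unit would need methyl oxidation and chain growth from the methylene carbon with E control. A5 itself presupposes the quaternary carbon with both neighbours, so the hardest stereochemical task is only moved upstream. The chosen plan makes that quaternary centre stereospecifically, and its step 12 has a fallback that sets C2' by ring fusion.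

Key step: step 8

Assumption: 28-deacetylbelamcandal is taken to have the formyl group syn to C6 and E geometry at both side-chain CH=C bonds, as written in the SMILES of compound 40.

Step 1
Reactants: 1 (S)-(+)-carvone
Product: 3 (5S,6S)-6-(hydroxymethyl)carvone, via lithium dienolate 2 (not isolated)
Conditions: LiN(i-Pr)2, THF, −78 °C; then CH2O (gas, cracked from paraformaldehyde), −78 °C
Reagents that add atoms: formaldehyde C=O
Why: Kinetic deprotonation at C6 gives the cross-conjugated dienolate, and the aldol addition to formaldehyde takes place anti to the neighbouring C5 isopropenyl group, which sets C6 trans to C5. Reaction type: directed aldol reaction (α'-hydroxymethylation of an enone).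

Step 2
Reactants: 3 (5S,6S)-6-(hydroxymethyl)carvone
Product: 4 silyl ether of 3
Conditions: t-BuMe2SiCl, imidazole, DMF, 0 °C → rt
Reagents that add atoms: tert-butyldimethylsilyl chloride CC(C)(C)[Si](C)(C)Cl
Why: Standard silylation of a primary alcohol; the ether keeps the hydroxyl out of the triflation and the organolithium step.

Step 3
Reactants: 4 silyl ether of 3
Product: 6 tetrasubstituted enol triflate, via lithium enolate 5 (not isolated)
Conditions: LiBH(s-Bu)3, THF, −78 °C; then PhNTf2, −78 → 0 °C
Reagents that add atoms: N-phenylbis(trifluoromethanesulfonimide) O=S(=O)(N(c1ccccc1)S(=O)(=O)C(F)(F)F)C(F)(F)F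
Why: The bulky borohydride adds hydride 1,4 to the β-unsubstituted enone and gives the C1=C2 enolate regiospecifically; O-triflation freezes this tetrasubstituted double bond. C6 is not enolised and keeps its configuration. Reaction type: conjugate reduction with enolate trapping.

Step 4
Reactants: 6 tetrasubstituted enol triflate
Product: 7 alkenyl trimethylstannane
Conditions: Me3SnSnMe3, Pd(PPh3)4 (5 mol%), LiCl, THF, 65 °C
Reagents that add atoms: hexamethylditin C[Sn](C)(C)[Sn](C)(C)C
Why: Palladium-catalysed stannylation of an enol triflate replaces C–O by C–Sn without moving the double bond and gives a handle for lithiation.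

Step 5
Reactants: 7 alkenyl trimethylstannane; 8 cyclobutanone
Product: 11 allylic cyclobutanol diol, via alkenyllithium 9 (not isolated), via lithium cyclobutanolate 10 (not isolated)
Conditions: MeLi, THF, −78 → 0 °C; 8, −78 °C; then Bu4NF (excess), rt
Reagents that add atoms: none
Why: Tin–lithium exchange gives the alkenyllithium, which adds 1,2 to the strained ketone; fluoride then frees the primary hydroxyl needed in step 6. The carbinol carbon is not stereogenic, so no stereocentre is set.

Step 6
Reactants: 11 allylic cyclobutanol diol
Product: 12 epoxy diol
Conditions: VO(acac)2 (5 mol%), t-BuOOH, CH2Cl2, 0 °C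
Reagents that add atoms: tert-butyl hydroperoxide CC(C)(C)OO
Why: Hydroxyl-directed epoxidation: the homoallylic CH2OH on stereogenic C6 binds vanadium and delivers oxygen to its own face of the C1=C2 bond, so the epoxide is syn to the arm. This sets C2 for good and C1 for the shift; the isopropenyl group is too remote from a hydroxyl to react.

Step 7
Reactants: 12 epoxy diol
Product: 13 epoxy cyclobutanol with primary silyl ether
Conditions: t-BuMe2SiCl, imidazole, CH2Cl2, 0 °C
Reagents that add atoms: tert-butyldimethylsilyl chloride CC(C)(C)[Si](C)(C)Cl
Why: Silylation is selective for the primary hydroxyl; the tertiary cyclobutanol stays free for the rearrangement.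

Step 8
Reactants: 13 epoxy cyclobutanol with primary silyl ether
Product: 14 spiro β-hydroxy cyclopentanone
Conditions: BF3·OEt2 (0.3 equiv), CH2Cl2, −78 → −40 °C; Et3N quench
Reagents that add atoms: none
Why: BF3 binds the epoxide oxygen; as the C1–O bond lengthens, the antiperiplanar cyclobutane C–C bond shifts from the carbinol carbon to C1, and the carbinol carbon, stabilised by its oxygen lone pair, becomes the ring B carbonyl C1' after loss of the hydroxyl proton. The closest known reaction type is the semipinacol rearrangement of 2,3-epoxy alcohols to β-hydroxy ketones, in its cyclobutanol ring-expansion form. Ring B is not closed by a cyclisation: the four-membered ring grows by one carbon through the 1,2-alkyl shift, so no ring-closure mode applies and the spiro junction is created at the migration terminus. The one new stereocentre, C1, is set by inversion at that terminus: the migrating CH2 (C4') enters anti to the departing oxygen, which leaves C1' on the face the epoxide oxygen occupied, cis to the C2 hydroxyl and to the C6 arm. The controlling element is the epoxide configuration fixed in step 6, and C2 keeps its oxygen and configuration because its C–O bond is not broken. The selectivity needed is cleavage at C1 and not at the equally substituted C2; it is secured by the assistance of the strained σ-bond and the carbinol oxygen, which is available only for ionisation at C1, and by relief of cyclobutane strain. The two cyclobutane CH2 groups are equivalent, and the low temperature and substoichiometric Lewis acid should leave the silyl ether and the isopropenyl group untouched.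

Step 9
Reactants: 14 spiro β-hydroxy cyclopentanone
Product: 15 bis-silyl ether
Conditions: t-BuMe2SiOTf, 2,6-lutidine, CH2Cl2, −78 → 0 °C
Reagents that add atoms: tert-butyldimethylsilyl trifluoromethanesulfonate CC(C)(C)[Si](C)(C)OS(=O)(=O)C(F)(F)F
Why: The silyl triflate silylates the hindered tertiary hydroxyl. The ether blocks retro-aldol cleavage under enolate conditions, keeps the C2 oxygen from attacking the arm triflate, and screens the C2 side of ring B in step 12.

Step 10
Reactants: 15 bis-silyl ether
Product: 16 primary alcohol with tertiary silyl ether
Conditions: HF·pyridine, pyridine, THF, 0 °C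
Reagents that add atoms: none
Why: A primary tert-butyldimethylsilyl ether is cleaved far faster than a tertiary one by buffered HF·pyridine, so only the arm is unmasked.

Step 11
Reactants: 16 primary alcohol with tertiary silyl ether
Product: 18 C6-allyl ketone, via primary triflate 17 (not isolated)
Conditions: Tf2O, 2,6-lutidine, CH2Cl2, −78 °C; then (CH2=CH)2CuMgBr (from CH2=CHMgBr and CuI), THF, −78 → −40 °C
Reagents that add atoms: vinylmagnesium bromide C=C[Mg]Br
Why: The primary triflate is displaced at low temperature by the divinylcuprate (SN2 coupling), which does not add to the hindered ketone. The arm becomes an allyl group, a two-carbon extension, and C6 is untouched.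

Step 12
Reactants: 18 C6-allyl ketone
Product: 20 C2' acetate keto ester, via lithium enolate 19 (not isolated)
Conditions: LiN(SiMe3)2, THF, −78 °C; BrCH2CO2Et, DMPU, −78 → −40 °C
Reagents that add atoms: ethyl bromoacetate CCOC(=O)CBr
Why: The ketone can enolise only toward C2', and the enolate is alkylated by the reactive α-bromo ester (enolate alkylation). The electrophile is expected to enter from the ring B face syn to C6, because the other face is flanked by the bulky silyloxy group on C2; this sets C2'.

Step 13
Reactants: 20 C2' acetate keto ester
Product: 21 β-hydroxy ketone ester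
Conditions: 48% aq. HF, MeCN, 0 °C → rt
Reagents that add atoms: none
Why: Acidic fluoride cleaves the tertiary silyl ether without basic conditions that could epimerise C2' or open the β-hydroxy ketone by retro-aldol reaction.

Step 14
Reactants: 21 β-hydroxy ketone ester
Product: 23 cis-fused γ-lactone, via hydroxy ester 22 (not isolated)
Conditions: Me4NBH(OAc)3, MeCN/AcOH, −20 °C → rt; then PPTS (cat.), CH2Cl2, rt
Reagents that add atoms: none
Why: Evans–Saksena reduction: the C2 hydroxyl exchanges onto boron and hydride is delivered through a six-membered transition state to the carbonyl face syn to C2. The new C1' hydroxyl therefore lies on the C6 side, anti to the C2 oxygen and cis to the acetate arm. Only this cis hydroxy ester can close to the five-membered lactone under mild acid, which also confirms the C2' configuration.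

Step 15
Reactants: 23 cis-fused γ-lactone
Product: 25 3-hydroxypropyl lactone, via alkylborane 24 (not isolated)
Conditions: (Me2CHCHMe)2BH (disiamylborane), THF, 0 °C; then NaBO3·4H2O, THF/H2O, rt
Reagents that add atoms: sodium perborate [Na+].[O-]B1OO1
Why: The bulky dialkylborane hydroborates the monosubstituted allyl double bond anti-Markovnikov in preference to the hindered 1,1-disubstituted isopropenyl group, and perborate oxidises the C–B bond without opening the lactone. Reaction type: hydroboration–oxidation.

Step 16
Reactants: 25 3-hydroxypropyl lactone
Product: 26 pivalate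
Conditions: t-BuCOCl, pyridine, DMAP (cat.), CH2Cl2, 0 °C → rt
Reagents that add atoms: pivaloyl chloride CC(C)(C)C(=O)Cl
Why: Only the primary hydroxyl is acylated; the pivalate has no enolisable hydrogen, survives steps 17–22 and is removed by the hydride of step 23.

Step 17
Reactants: 26 pivalate
Product: 28 α-methylene aldehyde, via allylic alcohol 27 (not isolated)
Conditions: SeO2 (0.5 equiv), t-BuOOH, CH2Cl2, rt; then MnO2, CH2Cl2, rt
Reagents that add atoms: tert-butyl hydroperoxide CC(C)(C)OO (oxygen source, passed on through selenium dioxide O=[Se]=O)
Why: Allylic oxidation by ene reaction and 2,3-sigmatropic shift attacks the methyl group of the 1,1-disubstituted alkene (CH3 before CH), and MnO2 converges the alcohol/aldehyde mixture on the aldehyde. The isopropenyl group is the only alkene left in the molecule at this stage.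

Step 18
Reactants: 28 α-methylene aldehyde
Product: 29 tetrasubstituted enal
Conditions: RhCl3·3H2O (10 mol%), EtOH, 75 °C
Reagents that add atoms: none
Why: A Rh–H species formed from RhCl3·3H2O adds to the methylene group and is lost again with the C5 hydrogen, which moves the double bond into the tetrasubstituted, conjugated position (rhodium-catalysed isomerisation of an α-methylene carbonyl compound). Position and geometry are under thermodynamic control, and allylic 1,3-strain with the C6 arm should place the small formyl group, not the methyl, syn to C6.

Step 19
Reactants: 29 tetrasubstituted enal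
Product: 30 dimethyl acetal
Conditions: HC(OMe)3, MeOH, PPTS (cat.), rt
Reagents that add atoms: trimethyl orthoformate COC(OC)OC; methanol CO
Why: Mild acetalisation with the orthoformate as water scavenger masks the aldehyde against the amide base of step 22 and the hydride of step 23; the weak acid is chosen to avoid migration of the double bond.

Step 20
Reactants: 31 6-methylhept-5-en-2-one
Product: 33 6-methylhepta-1,5-dien-2-yl triflate, via lithium enolate 32 (not isolated)
Conditions: LiN(i-Pr)2, THF, −78 °C; PhNTf2, −78 → 0 °C
Reagents that add atoms: N-phenylbis(trifluoromethanesulfonimide) O=S(=O)(N(c1ccccc1)S(=O)(=O)C(F)(F)F)C(F)(F)F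
Why: Kinetic deprotonation of the methyl ketone at the methyl group and O-triflation give the terminal enol triflate.

Step 21
Reactants: 33 6-methylhepta-1,5-dien-2-yl triflate
Product: 34 (2E)-8-methyl-4-methylidenenona-2,7-dienal
Conditions: acrolein, Pd(OAc)2 (5 mol%), PPh3, Et3N, DMF, 60 °C
Reagents that add atoms: acrolein C=CC=O
Why: Heck reaction of the alkenyl triflate with acrolein; syn insertion and syn β-hydride elimination give the E enal.

Step 22
Reactants: 30 dimethyl acetal; 34 (2E)-8-methyl-4-methylidenenona-2,7-dienal
Product: 38 (E)-α-alkylidene lactone, via dilithio lactone enolate 35 (not isolated), via aldolate 36 (not isolated), via aldol acetate 37 (not isolated)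
Conditions: LiN(i-Pr)2 (2.2 equiv), THF, −78 °C; 34; Ac2O, −78 → 0 °C; DBU, rt
Reagents that add atoms: none
Why: The lactone enolate (the tertiary hydroxyl takes the second equivalent of base) adds 1,2 to the enal, the aldolate is acetylated and DBU eliminates acetate (aldol condensation by E1cB elimination). The E isomer, with the dienyl chain turned away from the lactone carbonyl and syn to C2', is the thermodynamically preferred product and is the geometry of the target.

Step 23
Reactants: 38 (E)-α-alkylidene lactone
Product: 39 tetraol dimethyl acetal
Conditions: i-Bu2AlH (excess), CH2Cl2, −78 → 0 °C; Rochelle salt work-up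
Reagents that add atoms: none
Why: i-Bu2AlH reduces the conjugated lactone 1,2 to the allylic primary alcohol and the C1' alcohol and cleaves the pivalate in the same operation; the acetal and the triene are inert to it.

Step 24
Reactants: 39 tetraol dimethyl acetal
Product: 40 28-deacetylbelamcandal
Conditions: PPTS (cat.), acetone/H2O, rt
Reagents that add atoms: water O
Why: The acetal of a conjugated aldehyde is hydrolysed under acid mild enough to spare the triene allylic alcohol; no stereocentre or alkene geometry is affected.

Compound list

1 | (S)-(+)-carvone | CC1=CC[C@@H](CC1=O)C(C)=C | starting material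
2 | lithium cross-conjugated dienolate of 1 (C1–OLi, C1=C6) | CC1=CC[C@@H](C=C1O[Li])C(C)=C | intermediate
3 | (5S,6S)-6-(hydroxymethyl)-2-methyl-5-(prop-1-en-2-yl)cyclohex-2-en-1-one (CH2OH trans to isopropenyl) | CC1=CC[C@H](C(C)=C)[C@@H](CO)C1=O | intermediate
4 | tert-butyldimethylsilyl ether of 3 | CC1=CC[C@H](C(C)=C)[C@@H](CO[Si](C)(C)C(C)(C)C)C1=O | intermediate
5 | lithium enolate (C1–OLi, C1=C2) from 1,4-reduction of 4 | CC1=C(O[Li])[C@H](CO[Si](C)(C)C(C)(C)C)[C@@H](C(C)=C)CC1 | intermediate
6 | trans-6-(silyloxymethyl)-2-methyl-5-isopropenylcyclohex-1-en-1-yl triflate | CC1=C(OS(=O)(=O)C(F)(F)F)[C@H](CO[Si](C)(C)C(C)(C)C)[C@@H](C(C)=C)CC1 | intermediate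
7 | alkenyl trimethylstannane (SnMe3 on C1 in place of OTf) | CC1=C([Sn](C)(C)C)[C@H](CO[Si](C)(C)C(C)(C)C)[C@@H](C(C)=C)CC1 | intermediate
8 | cyclobutanone | O=C1CCC1 | starting material
9 | alkenyllithium (Li on C1) | CC1=C([Li])[C@H](CO[Si](C)(C)C(C)(C)C)[C@@H](C(C)=C)CC1 | intermediate
10 | lithium alkoxide of the silyl-protected 1-(cyclohexenyl)cyclobutanol | CC1=C(C2(O[Li])CCC2)[C@H](CO[Si](C)(C)C(C)(C)C)[C@@H](C(C)=C)CC1 | intermediate
11 | 1-[trans-6-(hydroxymethyl)-2-methyl-5-isopropenylcyclohex-1-en-1-yl]cyclobutan-1-ol | CC1=C(C2(O)CCC2)[C@H](CO)[C@@H](C(C)=C)CC1 | intermediate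
12 | epoxy diol (C1–C2 epoxide, oxygen syn to CH2OH and anti to isopropenyl) | OC1(CCC1)[C@@]23O[C@@]3(C)CC[C@H](C(C)=C)[C@H]2CO | intermediate
13 | epoxy cyclobutanol with primary tert-butyldimethylsilyl ether (precursor of the key step) | OC1(CCC1)[C@@]23O[C@@]3(C)CC[C@H](C(C)=C)[C@H]2CO[Si](C)(C)C(C)(C)C | intermediate
14 | spiro β-hydroxy cyclopentanone (C1' carbonyl carbon cis to the C2 hydroxyl and to the C6 CH2OSi arm; isopropenyl trans to the arm) | C1CC[C@]2([C@H](CO[Si](C)(C)C(C)(C)C)[C@@H](C(C)=C)CC[C@]2(C)O)C1=O | intermediate
15 | bis(tert-butyldimethylsilyl) ether of 14 | C1CC[C@]2([C@H](CO[Si](C)(C)C(C)(C)C)[C@@H](C(C)=C)CC[C@]2(C)O[Si](C)(C)C(C)(C)C)C1=O | intermediate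
16 | primary alcohol with tertiary silyl ether | C1CC[C@]2([C@H](CO)[C@@H](C(C)=C)CC[C@]2(C)O[Si](C)(C)C(C)(C)C)C1=O | intermediate
17 | primary triflate of 16 | C1CC[C@]2([C@H](COS(=O)(=O)C(F)(F)F)[C@@H](C(C)=C)CC[C@]2(C)O[Si](C)(C)C(C)(C)C)C1=O | intermediate
18 | C6-allyl spiro ketone with tertiary silyl ether | C1CC[C@]2([C@H](CC=C)[C@@H](C(C)=C)CC[C@]2(C)O[Si](C)(C)C(C)(C)C)C1=O | intermediate
19 | lithium enolate of 18 (C1'–OLi, C1'=C2') | [Li]OC1=CCC[C@]12[C@H](CC=C)[C@@H](C(C)=C)CC[C@]2(C)O[Si](C)(C)C(C)(C)C | intermediate
20 | keto ester (CH2CO2Et on C2', on the ring B face syn to C6) | CCOC(=O)C[C@@H]1CC[C@]2([C@H](CC=C)[C@@H](C(C)=C)CC[C@]2(C)O[Si](C)(C)C(C)(C)C)C1=O | intermediate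
21 | β-hydroxy ketone ester (free C2 hydroxyl) | CCOC(=O)C[C@@H]1CC[C@]2([C@H](CC=C)[C@@H](C(C)=C)CC[C@]2(C)O)C1=O | intermediate
22 | hydroxy ester (C1' hydroxyl cis to the acetate arm, anti to the C2 oxygen) | CCOC(=O)C[C@@H]1CC[C@]2([C@H](CC=C)[C@@H](C(C)=C)CC[C@]2(C)O)[C@@H]1O | intermediate
23 | cis-fused γ-lactone on C1'/C2' with C6 allyl and C5 isopropenyl | O=C1C[C@@H]2CC[C@]3([C@H](CC=C)[C@@H](C(C)=C)CC[C@]3(C)O)[C@@H]2O1 | intermediate
24 | disiamylborane adduct of 23 (boron on the terminal arm carbon) | O=C1C[C@@H]2CC[C@]3([C@H](CCCB(C(C)C(C)C)C(C)C(C)C)[C@@H](C(C)=C)CC[C@]3(C)O)[C@@H]2O1 | intermediate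
25 | 3-hydroxypropyl lactone | O=C1C[C@@H]2CC[C@]3([C@H](CCCO)[C@@H](C(C)=C)CC[C@]3(C)O)[C@@H]2O1 | intermediate
26 | pivalate of 25 | O=C1C[C@@H]2CC[C@]3([C@H](CCCOC(=O)C(C)(C)C)[C@@H](C(C)=C)CC[C@]3(C)O)[C@@H]2O1 | intermediate
27 | 2-substituted allyl alcohol (CH2=C(CH2OH) on C5) | O=C1C[C@@H]2CC[C@]3([C@H](CCCOC(=O)C(C)(C)C)[C@@H](C(CO)=C)CC[C@]3(C)O)[C@@H]2O1 | intermediate
28 | α-methylene aldehyde (CH2=C(CHO) on C5) | O=C1C[C@@H]2CC[C@]3([C@H](CCCOC(=O)C(C)(C)C)[C@@H](C(C=O)=C)CC[C@]3(C)O)[C@@H]2O1 | intermediate
29 | tetrasubstituted (Z)-enal (C5=C(CH3)CHO, formyl syn to C6) | O=C1C[C@@H]2CC[C@]3([C@H](CCCOC(=O)C(C)(C)C)/C(=C(/C)C=O)CC[C@]3(C)O)[C@@H]2O1 | intermediate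
30 | dimethyl acetal of 29 | O=C1C[C@@H]2CC[C@]3([C@H](CCCOC(=O)C(C)(C)C)/C(=C(/C)C(OC)OC)CC[C@]3(C)O)[C@@H]2O1 | intermediate
31 | 6-methylhept-5-en-2-one | CC(C)=CCCC(C)=O | starting material
32 | terminal lithium enolate of 31 | CC(C)=CCCC(=C)O[Li] | intermediate
33 | 6-methylhepta-1,5-dien-2-yl trifluoromethanesulfonate | CC(C)=CCCC(=C)OS(=O)(=O)C(F)(F)F | intermediate
34 | (2E)-8-methyl-4-methylidenenona-2,7-dienal | CC(C)=CCCC(=C)/C=C/C=O | intermediate
35 | dilithio species of 30 (lactone enolate and C2 alkoxide) | [Li]OC1=C[C@@H]2CC[C@]3([C@H](CCCOC(=O)C(C)(C)C)/C(=C(/C)C(OC)OC)CC[C@]3(C)O[Li])[C@@H]2O1 | intermediate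
36 | aldolate (dilithium salt; the two new centres as mixtures of epimers) | O=C1C(C(O[Li])/C=C/C(=C)CCC=C(C)C)[C@@H]2CC[C@]3([C@H](CCCOC(=O)C(C)(C)C)/C(=C(/C)C(OC)OC)CC[C@]3(C)O[Li])[C@@H]2O1 | intermediate
37 | aldol acetate (C2 alkoxide still lithiated; the two new centres as mixtures of epimers) | O=C1C(C(OC(C)=O)/C=C/C(=C)CCC=C(C)C)[C@@H]2CC[C@]3([C@H](CCCOC(=O)C(C)(C)C)/C(=C(/C)C(OC)OC)CC[C@]3(C)O[Li])[C@@H]2O1 | intermediate
38 | (E)-α-alkylidene lactone (trienyl chain anti to the lactone carbonyl, syn to C2') | O=C1/C(=C/C=C/C(=C)CCC=C(C)C)[C@@H]2CC[C@]3([C@H](CCCOC(=O)C(C)(C)C)/C(=C(/C)C(OC)OC)CC[C@]3(C)O)[C@@H]2O1 | intermediate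
39 | dimethyl acetal of the target | C=C(/C=C/C=C(/CO)[C@@H]1CC[C@]2([C@H](CCCO)/C(=C(/C)C(OC)OC)CC[C@]2(C)O)[C@@H]1O)CCC=C(C)C | intermediate
40 | 28-deacetylbelamcandal | C=C(/C=C/C=C(/CO)[C@@H]1CC[C@]2([C@H](CCCO)/C(=C(/C)C=O)CC[C@]2(C)O)[C@@H]1O)CCC=C(C)C | target

Total step count: 24 (22 on the main line, 2 for the dienal). Longest linear sequence: 22 steps (steps 1–19 and 22–24, from carvone).

Least certain steps

Step 8 (key step). The most likely failure is loss of regiocontrol in the C–O cleavage: the epoxide could open at C2 without participation of the cyclobutane bond and then lose a proton to give allylic alcohols, or the Lewis acid could strip the silyl ether. Fallback: from 13, silylation of the cyclobutanol (1-(trimethylsilyl)imidazole) would give the trimethylsilyl ether F1. Its rearrangement with TiCl4 in CH2Cl2 at −78 °C is a chelation-organised semipinacol shift of an epoxy silyl ether, in which the titanium bridges the two oxygens and the silyl group is lost as the ketone forms; aqueous work-up would return hydroxy ketone 14.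

Step 12. The risk is poor facial discrimination at C2', because the controlling groups sit on carbons one bond beyond the spiro centre; a second alkylation could also occur. Fallback, which sets C2' from C1' by ring fusion: from 18, dehydrogenation with 2-iodoxybenzoic acid in DMSO at 70 °C would give the cyclopentenone F2. Desilylation (aq. HF, MeCN) would give the hydroxy enone F3, and directed 1,2-reduction with Me4NBH(OAc)3 the allylic alcohol F4 (hydroxyl on the C6 side). Ethyl vinyl ether and N-bromosuccinimide would give the bromoacetal F5. Ueno–Stork radical cyclisation (Bu3SnH, AIBN, benzene, 80 °C) forms the C2'–CH2 bond necessarily cis to the C1' oxygen and would give the bicyclic acetal F6. Oxidation with CrO3/H2SO4 in acetone then returns lactone 23.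

Step 18. The Rh–H species may fail to add to the hindered, electron-poor methylene group, the aldehyde may be decarbonylated, or the geometric equilibrium may be less one-sided than argued. Fallback: from 28, conjugate reduction with [(Ph3P)CuH]6 would give the saturated aldehyde F7. α-Bromination through the enol (PhNMe3Br3, THF) would give the α-bromo aldehyde F8. Dehydrobromination with LiBr/Li2CO3 in DMF at 100 °C, which favours the more substituted conjugated alkene, returns enal 29.

Step 6. Oxygen delivery could come under the control of the tertiary cyclobutanol hydroxyl instead of the hydroxymethyl group and reach the face anti to the arm. Fallback, which leaves only one hydroxyl able to direct: from 11, Me3SiCl/Et3N would give the bis(trimethylsilyl) ether F9. Brief K2CO3/MeOH at 0 °C would free only the primary hydroxyl and give the mono-silyl ether F10. Epoxidation with VO(acac)2/t-BuOOH would give the epoxy silyl ether F11, and longer K2CO3/MeOH treatment returns epoxy diol 12.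

Step 5. Tin–lithium exchange at the fully substituted alkenyl carbon may be sluggish, and the basic alkenyllithium may enolise cyclobutanone instead of adding. Fallback: from 7, iododestannylation (I2, CH2Cl2, 0 °C) would give the alkenyl iodide F12. Iodine–lithium exchange with t-BuLi at −78 °C leads to 9, transmetalation with CeCl3 gives a less basic organocerium reagent, and addition to 8 gives alkoxide 10 and, after Bu4NF, diol 11.

Step 15. Chemoselectivity between the allyl and isopropenyl double bonds could be lost, and the tertiary hydroxyl consumes borane. Fallback: from 23, an aldehyde-selective Wacker oxidation (PdCl2(PhCN)2, CuCl2, AgNO2, O2, t-BuOH/MeNO2), to which 1,1-disubstituted alkenes are inert, would give the aldehyde F13; NaBH4 in MeOH at 0 °C returns alcohol 25.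

Further compounds

F1 | step 8 | trimethylsilyl ether of epoxy cyclobutanol 13 | C[Si](C)(C)OC1(CCC1)[C@@]23O[C@@]3(C)CC[C@H](C(C)=C)[C@H]2CO[Si](C)(C)C(C)(C)C
F2 | step 12 | spiro cyclopent-2-enone (C2'=C3') with tertiary silyl ether | O=C1C=CC[C@]12[C@H](CC=C)[C@@H](C(C)=C)CC[C@]2(C)O[Si](C)(C)C(C)(C)C
F3 | step 12 | hydroxy enone | O=C1C=CC[C@]12[C@H](CC=C)[C@@H](C(C)=C)CC[C@]2(C)O
F4 | step 12 | ring B allylic alcohol (C1' hydroxyl on the C6 side) | O[C@@H]1C=CC[C@]12[C@H](CC=C)[C@@H](C(C)=C)CC[C@]2(C)O
F5 | step 12 | bromoacetal of F4 (acetal carbon as a mixture) | CCOC(CBr)O[C@@H]1C=CC[C@]12[C@H](CC=C)[C@@H](C(C)=C)CC[C@]2(C)O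
F6 | step 12 | cis-fused 2-ethoxytetrahydrofuran (acetal carbon as a mixture) | CCOC1C[C@@H]2CC[C@]3([C@H](CC=C)[C@@H](C(C)=C)CC[C@]3(C)O)[C@@H]2O1
F7 | step 18 | saturated aldehyde (CH(CH3)CHO on C5, new centre as a mixture) | O=C1C[C@@H]2CC[C@]3([C@H](CCCOC(=O)C(C)(C)C)[C@@H](C(C)C=O)CC[C@]3(C)O)[C@@H]2O1
F8 | step 18 | α-bromo aldehyde (new centre as a mixture) | O=C1C[C@@H]2CC[C@]3([C@H](CCCOC(=O)C(C)(C)C)[C@@H](C(C)(Br)C=O)CC[C@]3(C)O)[C@@H]2O1
F9 | step 6 | bis(trimethylsilyl) ether of diol 11 | CC1=C(C2(O[Si](C)(C)C)CCC2)[C@H](CO[Si](C)(C)C)[C@@H](C(C)=C)CC1
F10 | step 6 | tertiary trimethylsilyl ether with free CH2OH | CC1=C(C2(O[Si](C)(C)C)CCC2)[C@H](CO)[C@@H](C(C)=C)CC1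
F11 | step 6 | epoxide of F10 (oxygen syn to CH2OH) | C[Si](C)(C)OC1(CCC1)[C@@]23O[C@@]3(C)CC[C@H](C(C)=C)[C@H]2CO
F12 | step 5 | alkenyl iodide (iodine on C1) | CC1=C(I)[C@H](CO[Si](C)(C)C(C)(C)C)[C@@H](C(C)=C)CC1
F13 | step 15 | arm aldehyde (CH2CH2CHO on C6) | O=C1C[C@@H]2CC[C@]3([C@H](CCC=O)[C@@H](C(C)=C)CC[C@]3(C)O)[C@@H]2O1
A1 | alternative 1 | methyl 8-oxo-1,4-dioxaspiro[4.5]dec-6-ene-7-carboxylate | COC(=O)C1=CC2(OCCO2)CCC1=O
A2 | alternative 1 | 2-allyl-2-carbomethoxy-3-[3-(tert-butyldimethylsilyloxy)propyl]cyclohexanone 4-ethylene ketal | C=CC[C@]2([C@H](CCCO[Si](C)(C)C(C)(C)C)C3(OCCO3)CCC2=O)C(=O)OC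
A3 | alternative 2 | cyclopentene whose quaternary carbon bears the enol triflate arm and the triethylsilyl-protected vinyl methyl carbinol | C1=CCC[C@@]1([C@H](CCCO[Si](C)(C)C(C)(C)C)/C(OS(=O)(=O)C(F)(F)F)=C(/C)C(=O)OC)[C@](C)(C=C)O[Si](CC)(CC)CC
A4 | alternative 2 | spiro[4.5]decadiene with the tetrasubstituted enoate in place | C1=CCC[C@]12[C@H](CCCO[Si](C)(C)C(C)(C)C)/C(=C(/C)C(=O)OC)CC[C@]2(C)O[Si](CC)(CC)CC
A5 | alternative 3 | quaternary aldehyde with homoprenyl arm on the ketal-protected ring A | O=C[C@]1(CCC=C(C)C)[C@H](CCCO[Si](C)(C)C(C)(C)C)C2(OCCO2)CC[C@]1(C)O[Si](CC)(CC)CC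
A6 | alternative 3 | spirocyclic cis-2-isopropenylcyclopentanol | C=C(C)[C@@H]1CC[C@]2([C@H](CCCO[Si](C)(C)C(C)(C)C)C3(OCCO3)CC[C@]2(C)O[Si](CC)(CC)CC)[C@@H]1O
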